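**Plan**
1. Locants: rings C (C1–C4, C4a, C9b) and D (C5a, C6–C9, C9a) and O5 follow dibenzofuran numbering. Ring A is the para-phenylene and ring B the phenol ring that carries the diaryl ether oxygen. CH2(a) is the bridge carbon on C7 and CH2(b) its neighbour on ring B.
2. Cuts, in retrosynthetic order: O5–C5a (furan ring, back to C4a–OH plus C5a–F); C7–CH2(a) (opens the 18-membered ring to a C7 bromide and a 3-arylpropanoic acid one carbon longer); the CH2–CH2 bond between rings A and C (olefination); C9a–C9b (biaryl coupling); ring A–O–ring B (SNAr).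
3. Enabling feature: CH2(a) ends a 2-arylethyl chain on ring B, so it is the decarboxylation radical of a dihydrocinnamic acid, and C7 is an unhindered position of ring D, para to C9a and meta to C5a. While O5–C5a is still open, rings C and D can twist about C9a–C9b, so the ring closes without bending an arene, and C5a–F is inert to nickel.
4. Forward: rings C and D are joined (steps 1–3) and rings A and B are joined (steps 4–5). Both halves are linked and saturated (steps 6–7) and the acid is armed (steps 8–9). The 18-membered ring closes at a cathode with loss of CO2 (step 10), and the furan ring arises last (steps 11–12), which flattens rings C and D.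
5. Helpers: the carboxyl carbon and the phthalimide leave in step 10, the three O-methyl groups in step 11, and the fluorine in step 12.
6. Stereochemistry: the target has no stereocentre. The E alkene of 10 is erased in step 7 and the biaryl axis of 5 and 10–15 in step 12.

Key step: step 10

Remark: the biaryl axis of 5 and 10–15 (three ortho substituents, one of them fluorine) is taken as configurationally labile or racemic. It is left unspecified in the SMILES because it ends in the planar dibenzofuran.

Step 1
Reactants: 1 diethyl (3,5-dimethoxybenzyl)phosphonate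
Product: 2 diethyl (2-bromo-3,5-dimethoxybenzyl)phosphonate
Conditions: NBS (1.0 equiv), MeCN, 0 °C, dark
Reagents that add atoms: N-bromosuccinimide, O=C1CCC(=O)N1Br
Why: Electrophilic aromatic bromination with NBS: the two methoxy groups of ring C jointly activate the two equivalent positions next to the CH2P arm (para to one OMe, ortho to the other), which are less crowded than the site between the two OMe groups, and the polar solvent in the dark suppresses benzylic radical bromination.

Step 2
Reactants: 2 diethyl (2-bromo-3,5-dimethoxybenzyl)phosphonate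
Product: 3 diethyl [3,5-dimethoxy-2-(4,4,5,5-tetramethyl-1,3,2-dioxaborolan-2-yl)benzyl]phosphonate
Conditions: B2pin2, Pd(dppf)Cl2 (5 mol %), KOAc, dioxane, 95 °C
Reagents that add atoms: bis(pinacolato)diboron, CC1(C)OB(OC1(C)C)B1OC(C)(C)C(C)(C)O1
Why: Miyaura borylation: zerovalent palladium inserts into the C–Br bond and the acetate-bound palladium exchanges with B2pin2, while KOAc is too weak a base to touch the benzylic phosphonate CH2 or to start a homocoupling.

Step 3
Reactants: 3 diethyl [3,5-dimethoxy-2-(4,4,5,5-tetramethyl-1,3,2-dioxaborolan-2-yl)benzyl]phosphonate; 4 4-bromo-2-fluoro-1-iodobenzene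
Product: 5 diethyl [(4'-bromo-2'-fluoro-4,6-dimethoxybiphenyl-2-yl)methyl]phosphonate
Conditions: Pd(PPh3)4 (5 mol %), K3PO4, dioxane/H2O, 85 °C, 4 in excess (2 equiv)
Reagents that add atoms: none
Why: Suzuki–Miyaura coupling with halogen selectivity: oxidative addition to the carbon–iodine bond of 4 is far faster than to its carbon–bromine bond and the carbon–fluorine bond is inert, so with 4 in excess only the C9a–C9b bond should form while Br (future C7) and F (future C5a) are kept.

Step 4
Reactants: 6 3-(3-hydroxy-4-methoxyphenyl)propanoic acid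
Product: 7 methyl 3-(3-hydroxy-4-methoxyphenyl)propanoate
Conditions: MeOH, H2SO4 (cat.), reflux
Reagents that add atoms: methanol, CO
Why: Fischer esterification: acid-catalysed acyl substitution in excess methanol masks the acid for the basic steps 5 and 6 and leaves the phenol free.

Step 5
Reactants: 7 methyl 3-(3-hydroxy-4-methoxyphenyl)propanoate; 8 4-fluorobenzaldehyde
Product: 9 methyl 3-[3-(4-formylphenoxy)-4-methoxyphenyl]propanoate
Conditions: K2CO3, DMF, 120 °C
Reagents that add atoms: none
Why: Nucleophilic aromatic substitution (SNAr): the para-formyl group stabilises the Meisenheimer adduct, so the phenoxide of 7 displaces fluoride and sets the ring A–O–ring B ether.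

Step 6
Reactants: 5 diethyl [(4'-bromo-2'-fluoro-4,6-dimethoxybiphenyl-2-yl)methyl]phosphonate; 9 methyl 3-[3-(4-formylphenoxy)-4-methoxyphenyl]propanoate
Product: 10 methyl 3-{3-[4-((E)-2-(4'-bromo-2'-fluoro-4,6-dimethoxybiphenyl-2-yl)vinyl)phenoxy]-4-methoxyphenyl}propanoate
Conditions: NaH (added last to 5 + 9), THF, 0 °C to rt
Reagents that add atoms: none
Why: Horner–Wadsworth–Emmons olefination: the benzylic phosphonate anion of 5 adds to the non-enolisable aldehyde of 9 faster than it meets the ester, and the resulting E alkene carries no lasting stereochemical information because step 7 saturates it.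

Step 7
Reactants: 10 methyl 3-{3-[4-((E)-2-(4'-bromo-2'-fluoro-4,6-dimethoxybiphenyl-2-yl)vinyl)phenoxy]-4-methoxyphenyl}propanoate
Product: 11 methyl 3-{3-[4-(2-(4'-bromo-2'-fluoro-4,6-dimethoxybiphenyl-2-yl)ethyl)phenoxy]-4-methoxyphenyl}propanoate
Conditions: TsNHNH2 (excess), NaOAc, DME/H2O, reflux
Reagents that add atoms: none
Why: Diimide reduction: HN=NH made in the flask delivers two hydrogens to the stilbene C=C in a concerted syn transfer and, unlike hydrogenation over palladium, does not cleave the aryl bromide.

Step 8
Reactants: 11 methyl 3-{3-[4-(2-(4'-bromo-2'-fluoro-4,6-dimethoxybiphenyl-2-yl)ethyl)phenoxy]-4-methoxyphenyl}propanoate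
Product: 12 3-{3-[4-(2-(4'-bromo-2'-fluoro-4,6-dimethoxybiphenyl-2-yl)ethyl)phenoxy]-4-methoxyphenyl}propanoic acid
Conditions: LiOH·H2O, THF/MeOH/H2O, rt; then 1 M HCl
Reagents that add atoms: lithium hydroxide, [Li+].[OH-]
Why: Saponification: hydroxide attacks the unhindered methyl ester by acyl substitution and nothing else in 11 is base-labile at room temperature.

Step 9
Reactants: 12 3-{3-[4-(2-(4'-bromo-2'-fluoro-4,6-dimethoxybiphenyl-2-yl)ethyl)phenoxy]-4-methoxyphenyl}propanoic acid
Product: 13 1,3-dioxoisoindolin-2-yl 3-{3-[4-(2-(4'-bromo-2'-fluoro-4,6-dimethoxybiphenyl-2-yl)ethyl)phenoxy]-4-methoxyphenyl}propanoate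
Conditions: N-hydroxyphthalimide, N,N'-diisopropylcarbodiimide, DMAP (cat.), CH2Cl2, rt
Reagents that add atoms: N-hydroxyphthalimide, O=C1c2ccccc2C(=O)N1O
Why: Carbodiimide (Steglich-type) esterification: the O-acylisourea of 12 is intercepted by N-hydroxyphthalimide to give the redox-active ester that stores the CH2(a) radical.

Step 10
Reactants: 13 1,3-dioxoisoindolin-2-yl 3-{3-[4-(2-(4'-bromo-2'-fluoro-4,6-dimethoxybiphenyl-2-yl)ethyl)phenoxy]-4-methoxyphenyl}propanoate
Product: 14 seco-furan macrocycle (18-membered ring C7–CH2(a)–CH2(b)–ring B–O–ring A–CH2CH2–C1, C9b–C9a; OMe at C3, at C4a and on ring B; F at C5a)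
Conditions: NiCl2·6H2O (0.5 equiv), 2,2'-bipyridine (0.5 equiv), AgNO3 (0.3 equiv), LiCl, NMP, undivided cell, Mg anode, reticulated vitreous carbon cathode, constant current, rt; 13 added by syringe pump (final 2 mM)
Reagents that add atoms: none
Why: Proposed new method: cathodic reduction turns NiCl2/2,2'-bipyridine into zerovalent nickel, which inserts into the C7–Br bond of ring D, while monovalent nickel or the silver-coated cathode passes one electron to the N-acyloxyphthalimide, which fragments to phthalimide anion, CO2 and the primary radical at CH2(a); the divalent aryl-nickel centre of the same molecule captures this radical and the trivalent nickel species releases the C7–CH2(a) bond by reductive elimination. The closest known reaction type is the intermolecular nickel-electrocatalytic decarboxylative arylation of primary alkyl redox-active esters with aryl bromides, so bond type and functional groups are precedented and only the ring-closing mode is new. One ring is closed, the 18-membered ring through rings A, B, C and D: radical capture first gives a 19-membered nickelacycle and reductive elimination contracts it by the nickel atom, an end-to-end closure with no competing smaller ring because any shorter contact would need a C–H or C–O bond to break. No stereocentre is formed. The step needs intramolecular over intermolecular coupling and radical capture over hydrogen abstraction, which are served by syringe-pump addition that keeps 13 below the nickel concentration and by the still open furan ring, since free torsion about C9a–C9b lets the chain ends meet without bending any arene. It also needs insertion into C–Br over C–F and C–O, which the bipyridine-nickel catalyst secures by itself, and the only rearrangement open to the 2-arylethyl radical, the 1,2-aryl shift, is degenerate.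

Step 11
Reactants: 14 seco-furan macrocycle, trimethyl ether
Product: 15 seco-furan macrocycle, triol (OH at C3, at C4a and on ring B; F at C5a)
Conditions: BBr3 (6 equiv), CH2Cl2, –78 °C to rt; then H2O
Reagents that add atoms: none
Why: Lewis-acid ether cleavage: BBr3 coordinates each aryl methyl ether oxygen and bromide removes the methyl group by SN2, while the diaryl ether, the aryl fluoride and the bibenzyl bridges are inert.

Step 12
Reactants: 15 seco-furan macrocycle, triol
Product: 16 asterelin A
Conditions: K2CO3, NMP (degassed, 0.01 M), 150 °C; then 1 M HCl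
Reagents that add atoms: none
Why: Intramolecular SNAr, the established closure of 2'-fluorobiphenyl-2-ols to dibenzofurans: of the three phenoxides only the one at C4a can reach C5a (five-membered ring), so fluoride leaves and rings C and D become coplanar.

**Compound list**
1 | diethyl (3,5-dimethoxybenzyl)phosphonate | CCOP(=O)(Cc1cc(OC)cc(OC)c1)OCC | starting material
2 | diethyl (2-bromo-3,5-dimethoxybenzyl)phosphonate | CCOP(=O)(Cc1cc(OC)cc(OC)c1Br)OCC | intermediate
3 | diethyl [3,5-dimethoxy-2-(4,4,5,5-tetramethyl-1,3,2-dioxaborolan-2-yl)benzyl]phosphonate | CCOP(=O)(Cc1cc(OC)cc(OC)c1B1OC(C)(C)C(C)(C)O1)OCC | intermediate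
4 | 4-bromo-2-fluoro-1-iodobenzene | Fc1cc(Br)ccc1I | starting material
5 | diethyl [(4'-bromo-2'-fluoro-4,6-dimethoxybiphenyl-2-yl)methyl]phosphonate | CCOP(=O)(Cc1cc(OC)cc(OC)c1-c1ccc(Br)cc1F)OCC | intermediate
6 | 3-(3-hydroxy-4-methoxyphenyl)propanoic acid | COc1ccc(CCC(=O)O)cc1O | starting material
7 | methyl 3-(3-hydroxy-4-methoxyphenyl)propanoate | COc1ccc(CCC(=O)OC)cc1O | intermediate
8 | 4-fluorobenzaldehyde | O=Cc1ccc(F)cc1 | starting material
9 | methyl 3-[3-(4-formylphenoxy)-4-methoxyphenyl]propanoate | COc1ccc(CCC(=O)OC)cc1Oc1ccc(C=O)cc1 | intermediate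
10 | methyl 3-{3-[4-((E)-2-(4'-bromo-2'-fluoro-4,6-dimethoxybiphenyl-2-yl)vinyl)phenoxy]-4-methoxyphenyl}propanoate | COC(=O)CCc1ccc(OC)c(Oc2ccc(/C=C/c3cc(OC)cc(OC)c3-c3ccc(Br)cc3F)cc2)c1 | intermediate
11 | methyl 3-{3-[4-(2-(4'-bromo-2'-fluoro-4,6-dimethoxybiphenyl-2-yl)ethyl)phenoxy]-4-methoxyphenyl}propanoate | COC(=O)CCc1ccc(OC)c(Oc2ccc(CCc3cc(OC)cc(OC)c3-c3ccc(Br)cc3F)cc2)c1 | intermediate
12 | 3-{3-[4-(2-(4'-bromo-2'-fluoro-4,6-dimethoxybiphenyl-2-yl)ethyl)phenoxy]-4-methoxyphenyl}propanoic acid | OC(=O)CCc1ccc(OC)c(Oc2ccc(CCc3cc(OC)cc(OC)c3-c3ccc(Br)cc3F)cc2)c1 | intermediate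
13 | 1,3-dioxoisoindolin-2-yl ester of 12 (redox-active ester) | O=C(CCc1ccc(OC)c(Oc2ccc(CCc3cc(OC)cc(OC)c3-c3ccc(Br)cc3F)cc2)c1)ON1C(=O)c2ccccc2C1=O | intermediate
14 | seco-furan macrocycle, trimethyl ether (F at C5a) | COc1cc2c(c(OC)c1)-c1ccc(cc1F)CCc1ccc(OC)c(c1)Oc1ccc(cc1)CC2 | intermediate
15 | seco-furan macrocycle, triol (F at C5a) | Oc1cc2c(c(O)c1)-c1ccc(cc1F)CCc1ccc(O)c(c1)Oc1ccc(cc1)CC2 | intermediate
16 | asterelin A | Oc1cc2c3c(c1)oc1cc(ccc13)CCc1ccc(O)c(c1)Oc1ccc(cc1)CC2 | target

Total step count: 12. Longest linear sequence: 10 (steps 1–3 and 6–12).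

**Steps most likely to fail**

1. Step 10 (the labelled step).
- What may go wrong: the ester may be reduced before nickel has inserted into the C7–Br bond, so the radical is lost by hydrogen abstraction from the solvent. Radical capture may also take place between two molecules and lead to oligomerisation.
- Fallback: it uses known chemistry, sets out from 13 and comes back at 14. Copper-catalysed decarboxylative borylation (Cu(acac)2, B2pin2, LiOH·H2O, MgCl2, dioxane/DMF, rt) leaves aryl bromides alone and would turn 13 into the primary alkyl pinacol boronate F1. An intramolecular sp3–sp2 Suzuki–Miyaura coupling at high dilution (Pd(OAc)2, RuPhos, K3PO4, toluene/H2O, 90 °C, syringe pump) would then join CH2(a) to C7. This is a two-electron manifold in which both partners sit in every molecule and no free radical has to be caught.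

2. Step 12.
- What may go wrong: flattening of rings C and D tightens the 18-membered ring. Addition of the C4a phenoxide to the unactivated C5a–F carbon may therefore be too slow below the temperature at which the electron-rich triphenoxide decays.
- Fallback: it inverts the order of the two ring closures, sets out from 12 and comes back at 16. BBr3 would strip the three methyl ethers of 12 to the open-chain fluoro triol acid F2. K2CO3 in hot NMP would close the furan ring on this unstrained compound to the 7-bromodibenzofuran diol acid F3. Ac2O/pyridine with aqueous work-up would give the diacetate acid F4, and N-hydroxyphthalimide with N,N'-diisopropylcarbodiimide the redox-active ester F5. The conditions of step 10 would give asterelin A diacetate F6, and K2CO3 in methanol would free 16. The strain is then taken up in an irreversible C–C reductive elimination instead of an SNAr addition.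

3. Step 3.
- What may go wrong: transmetalation of the doubly ortho-substituted, electron-rich boronate may be slow, which allows protodeboronation. The halogen selectivity may also erode at the temperature needed.
- Fallback: it sets out from 2 (step 2 is skipped) and comes back at 5. The hindered bromide 2 would be coupled with purchased 4-amino-2-fluorophenylboronic acid pinacol ester (Pd(OAc)2, SPhos, K3PO4, toluene/H2O, 100 °C). Here the boron partner is unhindered and no second halogen limits the choice of ligand, and the product would be the aminobiaryl phosphonate F7. A Sandmeyer bromination (t-BuONO, CuBr2, MeCN, 0 °C to rt) would then put bromine in place of the amino group.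

Further compounds
F1 | step 10 | 2-{2-[3-(4-(2-(4'-bromo-2'-fluoro-4,6-dimethoxybiphenyl-2-yl)ethyl)phenoxy)-4-methoxyphenyl]ethyl}-4,4,5,5-tetramethyl-1,3,2-dioxaborolane | CC1(C)OB(CCc2ccc(OC)c(Oc3ccc(CCc4cc(OC)cc(OC)c4-c4ccc(Br)cc4F)cc3)c2)OC1(C)C
F2 | step 12 | 3-{3-[4-(2-(4'-bromo-2'-fluoro-4,6-dihydroxybiphenyl-2-yl)ethyl)phenoxy]-4-hydroxyphenyl}propanoic acid | OC(=O)CCc1ccc(O)c(Oc2ccc(CCc3cc(O)cc(O)c3-c3ccc(Br)cc3F)cc2)c1
F3 | step 12 | 3-{3-[4-(2-(7-bromo-3-hydroxydibenzofuran-1-yl)ethyl)phenoxy]-4-hydroxyphenyl}propanoic acid | OC(=O)CCc1ccc(O)c(Oc2ccc(CCc3cc(O)cc4oc5cc(Br)ccc5c34)cc2)c1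
F4 | step 12 | 3-{4-acetoxy-3-[4-(2-(3-acetoxy-7-bromodibenzofuran-1-yl)ethyl)phenoxy]phenyl}propanoic acid | OC(=O)CCc1ccc(OC(C)=O)c(Oc2ccc(CCc3cc(OC(C)=O)cc4oc5cc(Br)ccc5c34)cc2)c1
F5 | step 12 | 1,3-dioxoisoindolin-2-yl ester of F4 | O=C(CCc1ccc(OC(C)=O)c(Oc2ccc(CCc3cc(OC(C)=O)cc4oc5cc(Br)ccc5c34)cc2)c1)ON1C(=O)c2ccccc2C1=O
F6 | step 12 | asterelin A diacetate | CC(=O)Oc1cc2c3c(c1)oc1cc(ccc13)CCc1ccc(OC(C)=O)c(c1)Oc1ccc(cc1)CC2
F7 | step 3 | diethyl [(4'-amino-2'-fluoro-4,6-dimethoxybiphenyl-2-yl)methyl]phosphonate | CCOP(=O)(Cc1cc(OC)cc(OC)c1-c1ccc(N)cc1F)OCC
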